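**Plan**
1. Retrosynthetic cuts, in order: the three O–Si bonds; the aryl–CH2 bond of the dihydrochalcone (Heck disconnection to a 5-bromochromene and an allylic alcohol of ring A); the two C–CH3 bonds of the side-chain carbinol; the C4–C4a bond of the pyran ring; the side-chain C=C (cross-metathesis); the C8a–O1 aryl ether bond (SNAr); the C2–allyl bond.
2. Forward: a silyl-capped alkynyl methyl ketone is allylated enantioselectively, the tertiary alkoxide is arylated, the allyl group becomes an E-enoate and the formyl group a silylated phenol. The pyran ring is then closed onto the arene, the enoate is turned into the tertiary allylic alcohol, ring A is joined and the silyl groups are removed.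
3. Enabling feature: C2 is a quaternary propargylic carbon bound to O1, so the terminal alkyne carbon (C4) lies over C4a. C4a is the only free ortho position of the C8a–O1 ether, because C8 carries oxygen. A 6-endo hydroarylation makes the C4–C4a bond and the C3=C4 alkene of the pyran ring at once and never breaks the C2–O1 bond.
4. Stereochemistry: C2 is set in step 1 by catalyst control and is not ionized afterwards; the E side-chain alkene comes from the cross-metathesis.

Key step: step 6

Assumption: in the diol-catalysed allylboration the silylalkynyl group of the ketone is taken to occupy the place of the aryl group of aryl methyl ketones, so that the (S)-diol gives the R carbinol; the configuration is to be confirmed by MTPA ester analysis before the route continues, and the antipodal diol serves if the sense proves opposite.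

**Step 1**
Reactants: 1 4-(trimethylsilyl)but-3-yn-2-one; 2 diisopropyl allylboronate
Product: 4 (3R)-3-methyl-1-(trimethylsilyl)hex-5-en-1-yn-3-ol, via borate ester 3 (not isolated)
Conditions: (S)-3,3'-dibromo-1,1'-bi-2-naphthol (15 mol%), PhCH3/PhCF3 3:1, −35 °C; then H2O
Reagents that add atoms: none
Why: Chiral-diol-catalysed asymmetric allylboration of a ketone, in which exchange of one isopropoxy group for the binaphthol gives a more Lewis-acidic chiral boronate that should deliver the allyl group through a closed chair transition state to the Re face of the ketone, setting the only stereocenter of the route as R.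

**Step 2**
Reactants: 4 (3R)-3-methyl-1-(trimethylsilyl)hex-5-en-1-yn-3-ol; 5 4-bromo-2-fluorobenzaldehyde
Product: 6 4-bromo-2-{[(3R)-3-methyl-1-(trimethylsilyl)hex-5-en-1-yn-3-yl]oxy}benzaldehyde
Conditions: KN(SiMe3)2, THF, −78 to 0 °C; then 5, 0 °C to rt
Reagents that add atoms: none
Why: SNAr in which the potassium tert-alkoxide should displace the fluoride ortho to the formyl group through a Meisenheimer adduct much faster than the para bromide, and since the carbinol C–O bond is not touched the configuration is retained.

**Step 3**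
Reactants: 6 4-bromo-2-{[(3R)-3-methyl-1-(trimethylsilyl)hex-5-en-1-yn-3-yl]oxy}benzaldehyde; 7 methyl acrylate (excess)
Product: 8 methyl (2E,5R)-5-(5-bromo-2-formylphenoxy)-5-methyl-7-(trimethylsilyl)hept-2-en-6-ynoate
Conditions: second-generation Hoveyda–Grubbs catalyst (5 mol%), CH2Cl2, 40 °C
Reagents that add atoms: none
Why: Olefin cross-metathesis of a terminal alkene with an acrylate should give the E enoate under thermodynamic control, the silyl-capped alkyne, aldehyde and aryl bromide being inert, and the electron-poor alkene so formed cannot act as a nucleophile toward the gold–alkyne complex of step 6.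

**Step 4**
Reactants: 8 methyl (2E,5R)-5-(5-bromo-2-formylphenoxy)-5-methyl-7-(trimethylsilyl)hept-2-en-6-ynoate
Product: 10 methyl (2E,5R)-5-(5-bromo-2-hydroxyphenoxy)-5-methylhept-2-en-6-ynoate, via aryl formate 9 (not isolated)
Conditions: mCPBA, CH2Cl2, 0 °C to rt; then K2CO3 (cat.), MeOH, 0 °C
Reagents that add atoms: 3-chloroperoxybenzoic acid, OOC(=O)c1cccc(Cl)c1
Why: Dakin-type Baeyer–Villiger oxidation in which the electron-rich ortho-alkoxyaryl group migrates to give the aryl formate, which mild methanolysis should cleave together with the alkynyl C–Si bond, while the enoate and the silylalkyne are not attacked by the peracid.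

**Step 5**
Reactants: 10 methyl (2E,5R)-5-(5-bromo-2-hydroxyphenoxy)-5-methylhept-2-en-6-ynoate
Product: 11 methyl (2E,5R)-5-{5-bromo-2-[(tert-butyldimethylsilyl)oxy]phenoxy}-5-methylhept-2-en-6-ynoate
Conditions: TBSCl, imidazole, DMF, rt
Reagents that add atoms: tert-butyldimethylsilyl chloride, CC(C)(C)[Si](C)(C)Cl
Why: Standard phenol silylation, which blocks 6-exo addition of the phenol oxygen to the alkyne in step 6 and installs a group that fluoride removes at the end.

**Step 6**
Reactants: 11 methyl (2E,5R)-5-{5-bromo-2-[(tert-butyldimethylsilyl)oxy]phenoxy}-5-methylhept-2-en-6-ynoate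
Product: 12 methyl (2E)-4-[(2R)-5-bromo-8-[(tert-butyldimethylsilyl)oxy]-2-methyl-2H-chromen-2-yl]but-2-enoate
Conditions: Ph3PAuNTf2 (3 mol%), CH2Cl2, rt, dark
Reagents that add atoms: none
Why: The cationic monovalent gold complex π-activates the terminal alkyne, the arene carbon ortho to the ether oxygen (future C4a) attacks the terminal alkyne carbon (future C4) anti to gold in a Friedel–Crafts-type step, and rearomatization followed by protodeauration of the vinylgold releases the 2H-chromene. The closest known reaction type is the gold- or platinum-catalysed intramolecular hydroarylation of aryl propargyl ethers to 2H-chromenes. The pyran ring closes in the 6-endo-dig mode. No new stereocenter is formed, and because the C2–O1 bond is never broken the configuration set in step 1 is carried over unchanged, which a thermal propargyl Claisen sequence with its C–O cleavage and ring-opened quinone methide would not allow. The step needs 6-endo rather than 5-exo closure and attack by the arene rather than by another nucleophile: the terminal alkyne and the quaternary propargylic carbon favour the endo path, only one ortho position is free because the other carries the silyloxy group, the phenol is capped, and the only other alkene is an electron-poor enoate.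

**Step 7**
Reactants: 12 methyl (2E)-4-[(2R)-5-bromo-8-[(tert-butyldimethylsilyl)oxy]-2-methyl-2H-chromen-2-yl]but-2-enoate
Product: 14 (3E)-5-[(2R)-5-bromo-8-[(tert-butyldimethylsilyl)oxy]-2-methyl-2H-chromen-2-yl]-2-methylpent-3-en-2-ol, via enone 13 (not isolated)
Conditions: MeMgBr, CeCl3, THF, −78 to 0 °C; aq. NH4Cl
Reagents that add atoms: methylmagnesium bromide, C[Mg]Br
Why: Double 1,2-addition of the weakly basic organocerium reagent to the ester through the enone should give the tertiary allylic alcohol without conjugate addition or γ-deprotonation with opening of the pyran ring, the aryl bromide and silyl ether being inert.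

**Step 8**
Reactants: 15 2,4-dihydroxybenzaldehyde
Product: 16 2,4-bis[(tert-butyldimethylsilyl)oxy]benzaldehyde
Conditions: TBSCl, imidazole, DMF, rt
Reagents that add atoms: tert-butyldimethylsilyl chloride, CC(C)(C)[Si](C)(C)Cl
Why: Standard silylation of both phenols, giving ring A the same fluoride-labile protection as the chromene half.

**Step 9**
Reactants: 16 2,4-bis[(tert-butyldimethylsilyl)oxy]benzaldehyde
Product: 17 rac-1-{2,4-bis[(tert-butyldimethylsilyl)oxy]phenyl}prop-2-en-1-ol
Conditions: CH2=CHMgBr, THF, −78 °C; aq. NH4Cl at −78 °C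
Reagents that add atoms: vinylmagnesium bromide, C=C[Mg]Br
Why: Grignard 1,2-addition to the aldehyde, quenched cold to avoid O-to-O silyl migration, gives the allylic alcohol as a racemate whose carbinol center is erased in step 10.

**Step 10**
Reactants: 14 (3E)-5-[(2R)-5-bromo-8-[(tert-butyldimethylsilyl)oxy]-2-methyl-2H-chromen-2-yl]-2-methylpent-3-en-2-ol; 17 rac-1-{2,4-bis[(tert-butyldimethylsilyl)oxy]phenyl}prop-2-en-1-ol
Product: 19 1-{2,4-bis[(tert-butyldimethylsilyl)oxy]phenyl}-3-{(2R)-8-[(tert-butyldimethylsilyl)oxy]-2-[(2E)-4-hydroxy-4-methylpent-2-en-1-yl]-2-methyl-2H-chromen-5-yl}propan-1-one, via enol 18 (not isolated)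
Conditions: Pd(OAc)2 (5 mol%), P(t-Bu)3·HBF4 (10 mol%), Cy2NMe, 1,4-dioxane, 80 °C
Reagents that add atoms: none
Why: Heck arylation of a secondary allylic alcohol, in which oxidative addition of the aryl bromide to zerovalent palladium, insertion at the terminal alkene carbon, β-hydride elimination toward the carbinol carbon and tautomerization of the enol should give the saturated β-aryl ketone directly, the disubstituted side-chain alkene and the ring alkene inserting far more slowly than the monosubstituted alkene.

**Step 11**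
Reactants: 19 1-{2,4-bis[(tert-butyldimethylsilyl)oxy]phenyl}-3-{(2R)-8-[(tert-butyldimethylsilyl)oxy]-2-[(2E)-4-hydroxy-4-methylpent-2-en-1-yl]-2-methyl-2H-chromen-5-yl}propan-1-one
Product: 20 1-(2,4-dihydroxyphenyl)-3-{(2R)-8-hydroxy-2-[(2E)-4-hydroxy-4-methylpent-2-en-1-yl]-2-methyl-2H-chromen-5-yl}propan-1-one
Conditions: Bu4NF, AcOH, THF, 0 °C
Reagents that add atoms: none
Why: Buffered fluoride should cleave the three aryl silyl ethers under conditions that leave the acid-sensitive tertiary allylic alcohol, the chromene and the ketone untouched.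

**Compound list**
1 | 4-(trimethylsilyl)but-3-yn-2-one | CC(=O)C#C[Si](C)(C)C | starting material
2 | diisopropyl allylboronate | C=CCB(OC(C)C)OC(C)C | starting material
3 | diisopropyl (3R)-3-methyl-1-(trimethylsilyl)hex-5-en-1-yn-3-yl borate | C=CC[C@](OB(OC(C)C)OC(C)C)(C)C#C[Si](C)(C)C | intermediate
4 | (3R)-3-methyl-1-(trimethylsilyl)hex-5-en-1-yn-3-ol | C=CC[C@](O)(C)C#C[Si](C)(C)C | intermediate
5 | 4-bromo-2-fluorobenzaldehyde | O=Cc1ccc(Br)cc1F | starting material
6 | 4-bromo-2-{[(3R)-3-methyl-1-(trimethylsilyl)hex-5-en-1-yn-3-yl]oxy}benzaldehyde | C=CC[C@](Oc1cc(Br)ccc1C=O)(C)C#C[Si](C)(C)C | intermediate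
7 | methyl acrylate | C=CC(=O)OC | starting material
8 | methyl (2E,5R)-5-(5-bromo-2-formylphenoxy)-5-methyl-7-(trimethylsilyl)hept-2-en-6-ynoate | COC(=O)/C=C/C[C@](Oc1cc(Br)ccc1C=O)(C)C#C[Si](C)(C)C | intermediate
9 | methyl (2E,5R)-5-[5-bromo-2-(formyloxy)phenoxy]-5-methyl-7-(trimethylsilyl)hept-2-en-6-ynoate | COC(=O)/C=C/C[C@](Oc1cc(Br)ccc1OC=O)(C)C#C[Si](C)(C)C | intermediate
10 | methyl (2E,5R)-5-(5-bromo-2-hydroxyphenoxy)-5-methylhept-2-en-6-ynoate | COC(=O)/C=C/C[C@](Oc1cc(Br)ccc1O)(C)C#C | intermediate
11 | methyl (2E,5R)-5-{5-bromo-2-[(tert-butyldimethylsilyl)oxy]phenoxy}-5-methylhept-2-en-6-ynoate | COC(=O)/C=C/C[C@](Oc1cc(Br)ccc1O[Si](C)(C)C(C)(C)C)(C)C#C | intermediate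
12 | methyl (2E)-4-[(2R)-5-bromo-8-[(tert-butyldimethylsilyl)oxy]-2-methyl-2H-chromen-2-yl]but-2-enoate | COC(=O)/C=C/C[C@]1(C)C=Cc2c(Br)ccc(O[Si](C)(C)C(C)(C)C)c2O1 | intermediate
13 | (3E)-5-[(2R)-5-bromo-8-[(tert-butyldimethylsilyl)oxy]-2-methyl-2H-chromen-2-yl]pent-3-en-2-one | CC(=O)/C=C/C[C@]1(C)C=Cc2c(Br)ccc(O[Si](C)(C)C(C)(C)C)c2O1 | intermediate
14 | (3E)-5-[(2R)-5-bromo-8-[(tert-butyldimethylsilyl)oxy]-2-methyl-2H-chromen-2-yl]-2-methylpent-3-en-2-ol | CC(C)(O)/C=C/C[C@]1(C)C=Cc2c(Br)ccc(O[Si](C)(C)C(C)(C)C)c2O1 | intermediate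
15 | 2,4-dihydroxybenzaldehyde | O=Cc1ccc(O)cc1O | starting material
16 | 2,4-bis[(tert-butyldimethylsilyl)oxy]benzaldehyde | O=Cc1ccc(O[Si](C)(C)C(C)(C)C)cc1O[Si](C)(C)C(C)(C)C | intermediate
17 | rac-1-{2,4-bis[(tert-butyldimethylsilyl)oxy]phenyl}prop-2-en-1-ol (racemate) | C=CC(O)c1ccc(O[Si](C)(C)C(C)(C)C)cc1O[Si](C)(C)C(C)(C)C | intermediate
18 | enol of 19, 1-{2,4-bis[(tert-butyldimethylsilyl)oxy]phenyl}-3-{(2R)-8-[(tert-butyldimethylsilyl)oxy]-2-[(2E)-4-hydroxy-4-methylpent-2-en-1-yl]-2-methyl-2H-chromen-5-yl}prop-1-en-1-ol (enol geometry open) | CC(C)(O)/C=C/C[C@]1(C)C=Cc2c(CC=C(O)c3ccc(O[Si](C)(C)C(C)(C)C)cc3O[Si](C)(C)C(C)(C)C)ccc(O[Si](C)(C)C(C)(C)C)c2O1 | intermediate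
19 | 1-{2,4-bis[(tert-butyldimethylsilyl)oxy]phenyl}-3-{(2R)-8-[(tert-butyldimethylsilyl)oxy]-2-[(2E)-4-hydroxy-4-methylpent-2-en-1-yl]-2-methyl-2H-chromen-5-yl}propan-1-one | CC(C)(O)/C=C/C[C@]1(C)C=Cc2c(CCC(=O)c3ccc(O[Si](C)(C)C(C)(C)C)cc3O[Si](C)(C)C(C)(C)C)ccc(O[Si](C)(C)C(C)(C)C)c2O1 | intermediate
20 | 1-(2,4-dihydroxyphenyl)-3-{(2R)-8-hydroxy-2-[(2E)-4-hydroxy-4-methylpent-2-en-1-yl]-2-methyl-2H-chromen-5-yl}propan-1-one | CC(C)(O)/C=C/C[C@]1(C)C=Cc2c(CCC(=O)c3ccc(O)cc3O)ccc(O)c2O1 | target

**Step count**
Total: 11 steps. Longest linear sequence: 9 steps (steps 1 to 7, 10 and 11).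

**Steps most likely to fail**

Step 1. The risk is poor or reversed facial selectivity, because methyl and the slim alkynyl group are sterically alike, together with uncatalysed background allylation of the electrophilic ynone. The fallback takes the stereocenter from the chiral pool. It does not set out from a numbered compound but replaces 1 and 2 by commercial (S)-2-methylglycidol, and it comes back to the route at 4. Opening of the epoxide at its CH2 terminus with CH2=CHMgBr and catalytic CuI should give (2R)-2-methylpent-4-ene-1,2-diol F1. Parikh–Doering oxidation of the primary alcohol (SO3·pyridine, DMSO, i-Pr2NEt) should give (2R)-2-hydroxy-2-methylpent-4-enal F2. Ohira–Bestmann homologation (dimethyl (1-diazo-2-oxopropyl)phosphonate, K2CO3, MeOH) should give (3R)-3-methylhex-5-en-1-yn-3-ol F3. Double deprotonation with n-BuLi and trapping with Me3SiCl should give trimethyl{[(3R)-3-methyl-1-(trimethylsilyl)hex-5-en-1-yn-3-yl]oxy}silane F4, whose O–Si bond is cleaved by citric acid in MeOH to give 4. No bond to the stereocenter is made or broken in this sequence.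

Step 2. The risk is reversible addition of the hindered alkoxide to the formyl group with hydride transfer between aldehyde molecules, slow substitution, and cleavage of the alkynyl C–Si bond by the alkoxide followed by acetylide addition to the aldehyde. The fallback sets out from 4 and comes back at 6. The formyl-activated arene is replaced by 4-bromo-2-fluorobenzonitrile, whose cyano group activates the fluoride but is not attacked. SNAr with the potassium alkoxide of 4 should give 4-bromo-2-{[(3R)-3-methyl-1-(trimethylsilyl)hex-5-en-1-yn-3-yl]oxy}benzonitrile F5. Partial reduction with i-Bu2AlH in toluene at −78 °C and acidic hydrolysis then gives aldehyde 6.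

Step 10. The risk is redox isomerization of the allylic alcohol partner by palladium hydride, β-hydride elimination toward the benzylic side giving an arylated allylic alcohol instead of the ketone, and slow oxidative addition to the hindered, electron-rich bromide. The fallback sets out from 14 and comes back at 19, and joins the ketone chain through a palladium homoenolate instead of a Heck insertion. Commercial methyl 2,4-dihydroxybenzoate is silylated (TBSCl, imidazole) to methyl 2,4-bis[(tert-butyldimethylsilyl)oxy]benzoate F6. Kulinkovich cyclopropanation (EtMgBr, Ti(O-i-Pr)4) should convert it to 1-{2,4-bis[(tert-butyldimethylsilyl)oxy]phenyl}cyclopropan-1-ol F7. Ring-opening cross-coupling of F7 with bromide 14 (Pd(OAc)2, a bulky biarylphosphine, K3PO4, toluene, 80 °C) should give the β-aryl ketone 19 directly.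

**Further compounds**
F1 | step 1 | (2R)-2-methylpent-4-ene-1,2-diol | C[C@](O)(CO)CC=C
F2 | step 1 | (2R)-2-hydroxy-2-methylpent-4-enal | C[C@](O)(C=O)CC=C
F3 | step 1 | (3R)-3-methylhex-5-en-1-yn-3-ol | C[C@](O)(C#C)CC=C
F4 | step 1 | trimethyl{[(3R)-3-methyl-1-(trimethylsilyl)hex-5-en-1-yn-3-yl]oxy}silane | C[C@](O[Si](C)(C)C)(C#C[Si](C)(C)C)CC=C
F5 | step 2 | 4-bromo-2-{[(3R)-3-methyl-1-(trimethylsilyl)hex-5-en-1-yn-3-yl]oxy}benzonitrile | C=CC[C@](Oc1cc(Br)ccc1C#N)(C)C#C[Si](C)(C)C
F6 | step 10 | methyl 2,4-bis[(tert-butyldimethylsilyl)oxy]benzoate | COC(=O)c1ccc(O[Si](C)(C)C(C)(C)C)cc1O[Si](C)(C)C(C)(C)C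
F7 | step 10 | 1-{2,4-bis[(tert-butyldimethylsilyl)oxy]phenyl}cyclopropan-1-ol | OC1(CC1)c1ccc(O[Si](C)(C)C(C)(C)C)cc1O[Si](C)(C)C(C)(C)C
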